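## Analysis of the target

The target is a 12-membered dilactone fused to two benzene rings: ring A is pentasubstituted and keeps one aromatic C–H, ring B is hexasubstituted. Both rings carry a methoxy group flanked by two hydroxyls, and ring B has a third hydroxyl where ring A has its hydrogen. On each ring a carboxyl and a 1-hydroxy-2-acyloxypropyl chain sit on neighbouring carbons, and the secondary oxygen of each chain is acylated by the carboxyl of the other ring, so the two halves are joined head to tail.

There are four stereocentres. The chain on ring B is (R,R) and the chain on ring A is (S,S). Within each chain the benzylic hydroxyl and the acyloxy group are syn, and the two chains have opposite handedness. The molecule therefore cannot come from dimerising one enantiomer, nor from one chiral reagent acting on both halves.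

The sensitive points are:
- each benzylic hydroxyl lies ortho to a lactone carbonyl (five-membered phthalide formation) and next to an acyloxy carbon (1,2-acyl shift);
- ring B is a hydroxyhydroquinone and oxidises in air;
- both carboxyls are di-ortho-substituted, and every hydroxy acid half would rather close its own six-membered lactone than the macrocycle.

The strategy rests on the two benzylic carbons of the macrocycle, one bonded to ring A next to its aromatic C–H and one bonded to ring B next to a phenolic carbon. Once the phenols are acylated these are the only benzylic C–H positions of the skeleton, and each neighbours a methyl-bearing acyloxy stereocentre that can be bought as an epoxide and can later direct a hydride.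

## Retrosynthetic reasoning

**34 from 33.** The five phenolic acetyl groups are removed last. They protect the oxidisable rings through the oxidation and reduction steps, and an aryl ester is cleaved under near-neutral conditions that the two hindered lactone linkages survive.

**33 from 32.** The two carbinol C–H bonds are traced back to the carbonyl groups of 32. Each ketone sits beside a methyl-bearing acyloxy stereocentre, so a non-chelating hydride delivered anti to the acyloxy group gives the syn carbinol on both sides. Because the two halves are mirror images, the same reagent gives (R) on one side and (S) on the other, which no single chiral reagent could do.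

**32 from 30.** Both benzylic C=O bonds are cut back to C–H, which gives the deoxy diolide 30, formed through monoketone 31. This is the disconnection the route is built around. It removes every benzylic oxygen from the macrocycle synthesis, so five-membered lactonisation and acyl migration cannot occur in any ester-forming step. The forward reaction must oxidise two methylene groups and nothing else.

**30 from 28 via 29.** The acetates are exchanged for benzyl ethers. Benzyl ethers tolerate the organometallic steps but would themselves be oxidised in the key step. They can be removed by hydrogenolysis precisely because 28 has no benzylic C–O bond in its skeleton.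

**28 from 26 via thioester 27.** The macrocycle is opened at the ester between the ring B carboxyl and the oxygen of the ring A chain. In 26 the acid sits on the ring whose own chain oxygen is already acylated, and the free hydroxyl sits on the ring whose carboxyl is already a hindered ester. No ring therefore holds an activated carboxyl and a free hydroxyl together.

**26 from 25, and 25 from 23 via 24.** The silyl ether is removed only after the ring B carboxyl is in place. That carboxyl is cut at its bond to the ring and traced to the aryl iodide 23. Ring B thus receives its carboxyl only after its chain oxygen has been acylated, which is what keeps it from closing a six-membered lactone on itself.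

**23 from 21 and 13 via acid chloride 22.** The first ester is cut at its acyl–oxygen bond. Forming it by acyl activation leaves the carbinol carbon of 21 untouched, so its configuration is retained and neither elimination nor participation by the neighbouring benzyloxy group can intervene.

**13 from 9 via 10, 11 and 12.** The ring A carboxyl is cut at its bond to the ring. It goes in by bromination of one of two equivalent positions, halogen–lithium exchange and carboxylation, with the chain hydroxyl silylated so that the acid cannot lactonise.

**9 from 6 and 7 via 8; 21 from 17 and 18 via 19 and 20.** Each aryl–CH2 bond is cut to an aryl Grignard reagent and an enantiomer of propylene oxide. The stereocentre is bought and is not a reacting centre in any later step. (S)-Epoxide 7 serves ring A and (R)-epoxide 18 serves ring B.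

**17 from 6 via 14, 15 and 16.** The extra oxygen of ring B is cut at its bond to the ring. In 6 the two positions between bromine and benzyloxy are equivalent and are the most acidic, so lithiation, borylation and oxidation place the oxygen without a regiochemical question.

**6 from 1 via 2, 3, 4 and 5.** The carbon–bromine bond is traced to a C–H bond of 1. This position is para to the methoxy group and meta to both hydroxyls, so neither electrophilic substitution nor directed lithiation reaches it. A sterically governed C–H borylation does, provided the benzyl groups are introduced only afterwards, because their phenyl rings would otherwise be borylated as well.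

## Alternatives that were turned down

**Alternative 1:** Ring B would be built from acyclic and four-membered-ring precursors. The disconnection cuts two ring B bonds and leads back to the squaric-acid-derived 4-alkenyl-4-hydroxycyclobutenone A1. On heating, A1 would open to a dienylketene and close to the hydroquinone ester A2, with all six substituents of ring B and both chain stereocentres (as an acetonide) in place.
- For it: the position of every ring B substituent is fixed by the connectivity of A1. On that point it is stronger than the lithiation and halogenation sequence used here for 17.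
- Against it: A2 is only one fragment. Ring A still has to be made separately. The acetonide has to be opened and its two oxygens told apart. Both ester bonds then have to be formed with a benzylic oxygen ortho to a carboxyl, which is exactly the situation that invites five-membered lactonisation and acyl shifts. A2 also carries three differently masked phenols and a free hydroquinone, which adds protecting-group steps.
- In its place, the chosen route derives both rings from the single arene 1, buys the methyl-bearing stereocentres, and keeps benzylic oxygen out of every ester-forming step.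

**Alternative 2:** The macrocycle would be cut at the oxygen–carbon bond between the ring A carboxylate and the methyl-bearing carbon, giving the alkynyl acid A3. Under gold catalysis the acid would add to the internal carbon of the terminal alkyne and close the 12-membered ring as the exocyclic enol ester A4. Hydrogenation of the methylene group would then create the methyl stereocentre.
- For it: the hindered carboxyl acts as a nucleophile and never needs acyl activation. On the ring closure itself this is as strong as, or stronger than, the thioester lactonisation of 26.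
- Against it: A4 is an acyl donor inside a medium ring. The propargylic silyl ether can ionise or rearrange under gold. The ring B ester carbonyl can compete for the activated alkyne. The hydrogenation must choose one face of the enol ester under macrocyclic control while benzylic C–O bonds are present. The first ester also has to be made with benzylic oxygen already in place.
- Comparison: the chosen route also relies on one substrate-controlled step (the reduction of 32), but it sets both benzylic centres at once, from ketones whose neighbouring stereocentres come from the chiral pool, and it needs no alkyne or enol ester chemistry.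

**Alternative 3:** Ring A would be formed last, by cutting the ring A carbon–carbon bond between the carboxyl-bearing carbon and the carbon bearing the carbinol chain. The precursor is the 16-membered triketo lactone A5. Mild base would make the methylene between ester and ketone add to the ketone next to the silyloxy carbon, and dehydration with enolisation would give the dilactone A6 with ring A as a free resorcinol.
- For it: the substitution pattern of ring A arises by itself, ring A emerges unprotected while ring B stays benzylated, and a 16-membered ring closes more easily than a 12-membered one.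
- Against it: A5 has three acidic carbon positions and four carbonyl groups, so several aldol and Claisen modes compete. The ketone that must accept the nucleophile has a silyloxy stereocentre on its α-carbon and an acyloxy group on its β-carbon, so base can epimerise it or expel the carboxylate and open the ring. Building A5 is also long.
- Comparison: the chosen route keeps both arenes intact from the first step and exposes no base-sensitive β-acyloxy ketone. Its price is a longer protecting-group sequence on the phenols.

Key step: step 17

## Route

Assumption: ring A is the benzene ring with one aromatic hydrogen and ring B the fully substituted one. The SMILES is read as (R,R) for the chain on ring B and (S,S) for the chain on ring A, with no further stereochemical element.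

Step 1
Reactants: 1 2-methoxyresorcinol
Product: 4 2-methoxy-5-(pinacolboryl)benzene-1,3-diol, via bis(O-boryl) ether 2 (not isolated), via C5-borylated bis(O-boryl) ether 3 (not isolated)
Conditions: HBpin (2.2 equiv), [Ir(OMe)(cod)]2 (cat.), dtbpy (cat.), THF, rt; then B2pin2, 80 °C; MeOH work-up
Reagents that add atoms: bis(pinacolato)diboron CC1(C)OB(OC1(C)C)B1OC(C)(C)C(C)(C)O1
Why: O-Borylation masks both phenols in the flask and makes the arene 1,2,3-trisubstituted, so the sterically governed iridium-catalysed C–H borylation can only take the position para to the methoxy group; methanol then cleaves the O–B bonds.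

Step 2
Reactants: 4 2-methoxy-5-(pinacolboryl)benzene-1,3-diol
Product: 5 2-[3,5-bis(benzyloxy)-4-methoxyphenyl]-4,4,5,5-tetramethyl-1,3,2-dioxaborolane
Conditions: BnBr, K2CO3, DMF, rt
Reagents that add atoms: benzyl bromide BrCc1ccccc1
Why: Williamson etherification of both phenols; an aryl pinacol boronate tolerates carbonate in DMF, and benzylating only now keeps the benzyl rings out of the borylation.

Step 3
Reactants: 5 2-[3,5-bis(benzyloxy)-4-methoxyphenyl]-4,4,5,5-tetramethyl-1,3,2-dioxaborolane
Product: 6 1,3-bis(benzyloxy)-5-bromo-2-methoxybenzene
Conditions: CuBr2 (3 equiv), MeOH/H2O 1:1, 80 °C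
Reagents that add atoms: copper dibromide [Cu+2].[Br-].[Br-]
Why: Copper-mediated ipso-bromodeboronation of an aryl pinacol boronate replaces C–B by C–Br at the same carbon and gives the halide needed for metalation.

Step 4
Reactants: 6 1,3-bis(benzyloxy)-5-bromo-2-methoxybenzene; 7 (S)-propylene oxide
Product: 9 (2S)-1-[3,5-bis(benzyloxy)-4-methoxyphenyl]propan-2-ol, via arylmagnesium bromide 8 (not isolated)
Conditions: Mg, THF, 40 °C; then CuI (10 mol%), 7, −30 to 0 °C; aq. NH4Cl
Reagents that add atoms: none
Why: Copper-catalysed opening of a monosubstituted epoxide by an aryl Grignard reagent takes place at the CH2 carbon, so the stereocentre of 7 is not a reacting centre and is carried over unchanged as (S).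

Step 5
Reactants: 9 (2S)-1-[3,5-bis(benzyloxy)-4-methoxyphenyl]propan-2-ol
Product: 10 tert-butyl{[(2S)-1-[3,5-bis(benzyloxy)-4-methoxyphenyl]propan-2-yl]oxy}dimethylsilane
Conditions: TBSCl, imidazole, DMF, rt
Reagents that add atoms: tert-butyldimethylsilyl chloride CC(C)(C)[Si](C)(C)Cl
Why: Standard silylation of a secondary alcohol; the silyl ether keeps this oxygen from lactonising onto the carboxyl that is introduced next to it.

Step 6
Reactants: 10 tert-butyl{[(2S)-1-[3,5-bis(benzyloxy)-4-methoxyphenyl]propan-2-yl]oxy}dimethylsilane
Product: 11 tert-butyl{[(2S)-1-[3,5-bis(benzyloxy)-2-bromo-4-methoxyphenyl]propan-2-yl]oxy}dimethylsilane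
Conditions: NBS (1.0 equiv), MeCN, 0 °C
Reagents that add atoms: N-bromosuccinimide O=C1CCC(=O)N1Br
Why: Electrophilic bromination goes ortho to one benzyloxy group and para to the other; the two open positions are equivalent by symmetry, so one equivalent should give one monobromide.

Step 7
Reactants: 11 tert-butyl{[(2S)-1-[3,5-bis(benzyloxy)-2-bromo-4-methoxyphenyl]propan-2-yl]oxy}dimethylsilane
Product: 13 2,4-bis(benzyloxy)-6-[(2S)-2-(tert-butyldimethylsilyloxy)propyl]-3-methoxybenzoic acid, via aryllithium 12 (not isolated)
Conditions: n-BuLi, THF, −78 °C; CO2; cold dilute HCl to pH 3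
Reagents that add atoms: carbon dioxide O=C=O
Why: Bromine–lithium exchange at −78 °C is faster than any attack on the benzyl or silyl ethers, and carboxylation of the aryllithium places the carboxyl ortho to the side chain.

Step 8
Reactants: 6 1,3-bis(benzyloxy)-5-bromo-2-methoxybenzene
Product: 16 2,4-bis(benzyloxy)-6-bromo-3-methoxyphenol, via ortho-lithiated bromide 14 (not isolated), via lithium aryl triisopropoxyborate 15 (not isolated)
Conditions: LiTMP, B(OiPr)3, THF, −78 °C; then AcOH, 30% H2O2, 0 °C to rt
Reagents that add atoms: hydrogen peroxide OO
Why: The two ring hydrogens of 6 are equivalent and lie between bromine and benzyloxy, the most acidic site; trapping the aryllithium in the flask as a borate outruns loss of LiBr, and peroxide oxidation turns C–B into C–O (directed ortho-metalation, borylation, oxidation).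

Step 9
Reactants: 16 2,4-bis(benzyloxy)-6-bromo-3-methoxyphenol
Product: 17 1,3,4-tris(benzyloxy)-5-bromo-2-methoxybenzene
Conditions: BnBr, K2CO3, DMF, 50 °C
Reagents that add atoms: benzyl bromide BrCc1ccccc1
Why: Williamson etherification of the new phenol gives ring B with its four oxygens in their final positions and uniform protection.

Step 10
Reactants: 17 1,3,4-tris(benzyloxy)-5-bromo-2-methoxybenzene; 18 (R)-propylene oxide
Product: 20 (2R)-1-[2,3,5-tris(benzyloxy)-4-methoxyphenyl]propan-2-ol, via arylmagnesium bromide 19 (not isolated)
Conditions: Mg, THF, 40 °C; then CuI (10 mol%), 18, −30 to 0 °C; aq. NH4Cl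
Reagents that add atoms: none
Why: Copper-catalysed epoxide opening by the aryl Grignard reagent at the CH2 carbon, as in step 4; the stereocentre of 18 is retained as (R).

Step 11
Reactants: 20 (2R)-1-[2,3,5-tris(benzyloxy)-4-methoxyphenyl]propan-2-ol
Product: 21 (2R)-1-[2,3,5-tris(benzyloxy)-6-iodo-4-methoxyphenyl]propan-2-ol
Conditions: NIS, MeCN, 0 °C to rt
Reagents that add atoms: N-iodosuccinimide O=C1CCC(=O)N1I
Why: Only one aromatic C–H is left on ring B, and it is ortho and para to benzyloxy groups, so electrophilic iodination can go nowhere else; the iodide stands in for the carboxyl until the side-chain oxygen has been acylated.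

Step 12
Reactants: 13 2,4-bis(benzyloxy)-6-[(2S)-2-(tert-butyldimethylsilyloxy)propyl]-3-methoxybenzoic acid; 21 (2R)-1-[2,3,5-tris(benzyloxy)-6-iodo-4-methoxyphenyl]propan-2-ol
Product: 23 (2R)-1-[2,3,5-tris(benzyloxy)-6-iodo-4-methoxyphenyl]propan-2-yl 2,4-bis(benzyloxy)-6-[(2S)-2-(tert-butyldimethylsilyloxy)propyl]-3-methoxybenzoate, via acid chloride 22 (not isolated)
Conditions: 1-chloro-N,N,2-trimethylprop-1-en-1-amine, CH2Cl2, 0 °C to rt; then 21, Et3N, DMAP, 40 °C
Reagents that add atoms: none
Why: The hindered acid is turned into its chloride under neutral conditions and acylates the secondary alcohol with DMAP; the C–O bond of the carbinol is not broken, so the (R) centre is retained, and ring B has no carboxyl yet that its own hydroxyl could attack.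

Step 13
Reactants: 23 (2R)-1-[2,3,5-tris(benzyloxy)-6-iodo-4-methoxyphenyl]propan-2-yl 2,4-bis(benzyloxy)-6-[(2S)-2-(tert-butyldimethylsilyloxy)propyl]-3-methoxybenzoate
Product: 25 3,4,6-tris(benzyloxy)-2-[(2R)-2-({2,4-bis(benzyloxy)-6-[(2S)-2-(tert-butyldimethylsilyloxy)propyl]-3-methoxybenzoyl}oxy)propyl]-5-methoxybenzoic acid, via arylmagnesium chloride 24 (not isolated)
Conditions: iPrMgCl·LiCl, THF, −40 to −20 °C; CO2; cold dilute HCl to pH 3
Reagents that add atoms: carbon dioxide O=C=O
Why: Iodine–magnesium exchange is accelerated by the ortho benzyloxy group and tolerates esters; the di-ortho-substituted benzoate is shielded against the arylmagnesium, which is then carboxylated.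

Step 14
Reactants: 25 3,4,6-tris(benzyloxy)-2-[(2R)-2-({2,4-bis(benzyloxy)-6-[(2S)-2-(tert-butyldimethylsilyloxy)propyl]-3-methoxybenzoyl}oxy)propyl]-5-methoxybenzoic acid
Product: 26 3,4,6-tris(benzyloxy)-2-[(2R)-2-({2,4-bis(benzyloxy)-6-[(2S)-2-hydroxypropyl]-3-methoxybenzoyl}oxy)propyl]-5-methoxybenzoic acid
Conditions: HF·pyridine, THF/pyridine, 0 °C to rt
Reagents that add atoms: none
Why: Fluoride cleaves the silyl ether under weakly acidic conditions, so no alkoxide is formed that could attack the neighbouring hindered ester and close a six-membered lactone.

Step 15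
Reactants: 26 3,4,6-tris(benzyloxy)-2-[(2R)-2-({2,4-bis(benzyloxy)-6-[(2S)-2-hydroxypropyl]-3-methoxybenzoyl}oxy)propyl]-5-methoxybenzoic acid
Product: 28 pentabenzyl deoxy diolide, via S-(2-pyridyl) thioester 27 (not isolated)
Conditions: 2,2'-dipyridyl disulfide, PPh3, toluene, rt; then slow addition into toluene at reflux (about 1 mM)
Reagents that add atoms: none
Why: Corey–Nicolaou macrolactonisation: the 2-pyridyl thioester is formed selectively at the acid and, at high dilution, the hydrogen-bonded hydroxyl attacks it to close the 12-membered ring; this double activation is established for di-ortho-substituted benzoic acids and leaves the carbinol configuration untouched.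

Step 16
Reactants: 28 pentabenzyl deoxy diolide
Product: 30 pentaacetate deoxy diolide, via pentaphenol deoxy diolide 29 (not isolated)
Conditions: H2 (1 atm), Pd/C, EtOAc/THF, rt; filtration under argon; then Ac2O, pyridine, DMAP, rt
Reagents that add atoms: acetic anhydride CC(=O)OC(C)=O
Why: Hydrogenolysis removes the five benzyl ethers and cannot touch the macrocycle, which has no benzylic C–O bond; the air-sensitive pentaphenol is acetylated at once, and the acetates are the protection needed for the oxidation.

Step 17
Reactants: 30 pentaacetate deoxy diolide
Product: 32 bis(α-acyloxy ketone) diolide, via ring A monoketone 31 (not isolated)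
Conditions: N-hydroxyphthalimide (0.3 equiv), Co(OAc)2·4H2O (5 mol%), O2 (1 atm), MeCN, 70 °C
Reagents that add atoms: dioxygen O=O
Why: The phthalimide N-oxyl radical, generated from N-hydroxyphthalimide by the cobalt/O2 couple, abstracts a benzylic hydrogen; the benzylic radical is trapped by O2, the peroxyl radical takes hydrogen from N-hydroxyphthalimide, and cobalt converts the hydroperoxide into the aryl ketone and water, first at the less hindered ring A methylene (31) and then at ring B. The closest known reaction type is the N-hydroxyphthalimide/Co(OAc)2 aerobic oxidation of alkylarene methylenes to aryl ketones. No ring is closed and no stereocentre is created; the two carbonyl C–O bonds are the only bonds formed. The selectivity needed is site selectivity: with all five phenols acetylated the two ring methylenes are the only benzylic C–H bonds of 30, both lie para to a methoxy group, and the electrophilic N-oxyl radical avoids the C–H on the neighbouring acyloxy carbon, the acetate methyls and the methoxy groups. The acetates also keep the oxygen-rich rings from being oxidised to quinones by trivalent cobalt. The methyl-bearing stereocentres become α to a ketone only as the product forms and the medium is neutral, so they should not epimerise. Over-oxidation is limited because the product has no benzylic C–H left.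

Step 18
Reactants: 32 bis(α-acyloxy ketone) diolide
Product: 33 syn,syn-diol pentaacetate
Conditions: BH3·SMe2, THF, −20 to 0 °C; MeOH quench
Reagents that add atoms: none
Why: Borane is a non-chelating, non-basic hydride source; in the polar Felkin–Anh arrangement the acyloxy group stands perpendicular to the carbonyl and hydride enters anti to it past the hydrogen, which turns the (R)-acyloxy ketone into the (R)-carbinol and the (S) one into the (S)-carbinol, the syn relationship on both sides. The product is an alkoxyborane and not an alkoxide, so it should not attack the ortho lactone carbonyl.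

Step 19
Reactants: 33 syn,syn-diol pentaacetate
Product: 34 CNP0086623.3 (target)
Conditions: NH4OAc (excess), degassed MeOH/H2O 4:1, rt, argon
Reagents that add atoms: none
Why: Aryl acetates are far more reactive acyl donors than the two hindered alkyl benzoate linkages and are solvolysed at near-neutral pH, which should spare the lactones and avoid base-induced acyl shifts; oxygen is excluded because ring B becomes a hydroxyhydroquinone.

## Compound list

1 | 2-methoxyresorcinol | COc1c(O)cccc1O | starting material
2 | 2,2'-[(2-methoxy-1,3-phenylene)bis(oxy)]bis(4,4,5,5-tetramethyl-1,3,2-dioxaborolane) | COc1c(OB2OC(C)(C)C(C)(C)O2)cccc1OB1OC(C)(C)C(C)(C)O1 | intermediate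
3 | C5-borylated bis(O-boryl) ether of 1 | COc1c(OB2OC(C)(C)C(C)(C)O2)cc(B2OC(C)(C)C(C)(C)O2)cc1OB1OC(C)(C)C(C)(C)O1 | intermediate
4 | 2-methoxy-5-(4,4,5,5-tetramethyl-1,3,2-dioxaborolan-2-yl)benzene-1,3-diol | COc1c(O)cc(B2OC(C)(C)C(C)(C)O2)cc1O | intermediate
5 | 2-[3,5-bis(benzyloxy)-4-methoxyphenyl]-4,4,5,5-tetramethyl-1,3,2-dioxaborolane | COc1c(OCc2ccccc2)cc(B2OC(C)(C)C(C)(C)O2)cc1OCc1ccccc1 | intermediate
6 | 1,3-bis(benzyloxy)-5-bromo-2-methoxybenzene | COc1c(OCc2ccccc2)cc(Br)cc1OCc1ccccc1 | intermediate
7 | (S)-propylene oxide | C[C@H]1CO1 | starting material
8 | [3,5-bis(benzyloxy)-4-methoxyphenyl]magnesium bromide | COc1c(OCc2ccccc2)cc([Mg]Br)cc1OCc1ccccc1 | intermediate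
9 | (2S)-1-[3,5-bis(benzyloxy)-4-methoxyphenyl]propan-2-ol | C[C@H](O)Cc1cc(OCc2ccccc2)c(OC)c(OCc2ccccc2)c1 | intermediate
10 | tert-butyl{[(2S)-1-[3,5-bis(benzyloxy)-4-methoxyphenyl]propan-2-yl]oxy}dimethylsilane | C[C@H](O[Si](C)(C)C(C)(C)C)Cc1cc(OCc2ccccc2)c(OC)c(OCc2ccccc2)c1 | intermediate
11 | tert-butyl{[(2S)-1-[3,5-bis(benzyloxy)-2-bromo-4-methoxyphenyl]propan-2-yl]oxy}dimethylsilane | C[C@H](O[Si](C)(C)C(C)(C)C)Cc1cc(OCc2ccccc2)c(OC)c(OCc2ccccc2)c1Br | intermediate
12 | aryllithium from 11 | C[C@H](O[Si](C)(C)C(C)(C)C)Cc1cc(OCc2ccccc2)c(OC)c(OCc2ccccc2)c1[Li] | intermediate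
13 | 2,4-bis(benzyloxy)-6-[(2S)-2-(tert-butyldimethylsilyloxy)propyl]-3-methoxybenzoic acid | C[C@H](O[Si](C)(C)C(C)(C)C)Cc1cc(OCc2ccccc2)c(OC)c(OCc2ccccc2)c1C(=O)O | intermediate
14 | [2,4-bis(benzyloxy)-6-bromo-3-methoxyphenyl]lithium | COc1c(OCc2ccccc2)cc(Br)c([Li])c1OCc1ccccc1 | intermediate
15 | lithium [2,4-bis(benzyloxy)-6-bromo-3-methoxyphenyl]tri(propan-2-yloxy)borate | [Li+].COc1c(OCc2ccccc2)cc(Br)c([B-](OC(C)C)(OC(C)C)OC(C)C)c1OCc1ccccc1 | intermediate
16 | 2,4-bis(benzyloxy)-6-bromo-3-methoxyphenol | COc1c(OCc2ccccc2)cc(Br)c(O)c1OCc1ccccc1 | intermediate
17 | 1,3,4-tris(benzyloxy)-5-bromo-2-methoxybenzene | COc1c(OCc2ccccc2)cc(Br)c(OCc2ccccc2)c1OCc1ccccc1 | intermediate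
18 | (R)-propylene oxide | C[C@@H]1CO1 | starting material
19 | [2,3,5-tris(benzyloxy)-4-methoxyphenyl]magnesium bromide | COc1c(OCc2ccccc2)cc([Mg]Br)c(OCc2ccccc2)c1OCc1ccccc1 | intermediate
20 | (2R)-1-[2,3,5-tris(benzyloxy)-4-methoxyphenyl]propan-2-ol | C[C@@H](O)Cc1cc(OCc2ccccc2)c(OC)c(OCc2ccccc2)c1OCc1ccccc1 | intermediate
21 | (2R)-1-[2,3,5-tris(benzyloxy)-6-iodo-4-methoxyphenyl]propan-2-ol | C[C@@H](O)Cc1c(I)c(OCc2ccccc2)c(OC)c(OCc2ccccc2)c1OCc1ccccc1 | intermediate
22 | 2,4-bis(benzyloxy)-6-[(2S)-2-(tert-butyldimethylsilyloxy)propyl]-3-methoxybenzoyl chloride | C[C@H](O[Si](C)(C)C(C)(C)C)Cc1cc(OCc2ccccc2)c(OC)c(OCc2ccccc2)c1C(Cl)=O | intermediate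
23 | (2R)-1-[2,3,5-tris(benzyloxy)-6-iodo-4-methoxyphenyl]propan-2-yl 2,4-bis(benzyloxy)-6-[(2S)-2-(tert-butyldimethylsilyloxy)propyl]-3-methoxybenzoate | C[C@H](O[Si](C)(C)C(C)(C)C)Cc1cc(OCc2ccccc2)c(OC)c(OCc2ccccc2)c1C(=O)O[C@H](C)Cc1c(I)c(OCc2ccccc2)c(OC)c(OCc2ccccc2)c1OCc1ccccc1 | intermediate
24 | arylmagnesium chloride from 23 | C[C@H](O[Si](C)(C)C(C)(C)C)Cc1cc(OCc2ccccc2)c(OC)c(OCc2ccccc2)c1C(=O)O[C@H](C)Cc1c([Mg]Cl)c(OCc2ccccc2)c(OC)c(OCc2ccccc2)c1OCc1ccccc1 | intermediate
25 | 3,4,6-tris(benzyloxy)-2-[(2R)-2-({2,4-bis(benzyloxy)-6-[(2S)-2-(tert-butyldimethylsilyloxy)propyl]-3-methoxybenzoyl}oxy)propyl]-5-methoxybenzoic acid | C[C@H](O[Si](C)(C)C(C)(C)C)Cc1cc(OCc2ccccc2)c(OC)c(OCc2ccccc2)c1C(=O)O[C@H](C)Cc1c(C(=O)O)c(OCc2ccccc2)c(OC)c(OCc2ccccc2)c1OCc1ccccc1 | intermediate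
26 | 3,4,6-tris(benzyloxy)-2-[(2R)-2-({2,4-bis(benzyloxy)-6-[(2S)-2-hydroxypropyl]-3-methoxybenzoyl}oxy)propyl]-5-methoxybenzoic acid (seco acid) | C[C@H](O)Cc1cc(OCc2ccccc2)c(OC)c(OCc2ccccc2)c1C(=O)O[C@H](C)Cc1c(C(=O)O)c(OCc2ccccc2)c(OC)c(OCc2ccccc2)c1OCc1ccccc1 | intermediate
27 | S-(pyridin-2-yl) thioester of 26 | C[C@H](O)Cc1cc(OCc2ccccc2)c(OC)c(OCc2ccccc2)c1C(=O)O[C@H](C)Cc1c(C(=O)Sc2ccccn2)c(OCc2ccccc2)c(OC)c(OCc2ccccc2)c1OCc1ccccc1 | intermediate
28 | pentabenzyl deoxy diolide (12-membered dilactone with both benzylic positions as CH2) | COc1c(OCc3ccccc3)cc2c(c1OCc1ccccc1)C(=O)O[C@H](C)Cc1c(OCc3ccccc3)c(OCc3ccccc3)c(OC)c(OCc3ccccc3)c1C(=O)O[C@@H](C)C2 | intermediate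
29 | pentaphenol deoxy diolide | COc1c(O)cc2c(c1O)C(=O)O[C@H](C)Cc1c(O)c(O)c(OC)c(O)c1C(=O)O[C@@H](C)C2 | intermediate
30 | pentaacetate deoxy diolide | COc1c(OC(C)=O)cc2c(c1OC(C)=O)C(=O)O[C@H](C)Cc1c(OC(C)=O)c(OC(C)=O)c(OC)c(OC(C)=O)c1C(=O)O[C@@H](C)C2 | intermediate
31 | ring A monoketone of 30 | COc1c(OC(C)=O)cc2c(c1OC(C)=O)C(=O)O[C@H](C)Cc1c(OC(C)=O)c(OC(C)=O)c(OC)c(OC(C)=O)c1C(=O)O[C@@H](C)C2=O | intermediate
32 | bis(α-acyloxy ketone) diolide pentaacetate | COc1c(OC(C)=O)cc2c(c1OC(C)=O)C(=O)O[C@H](C)C(=O)c1c(OC(C)=O)c(OC(C)=O)c(OC)c(OC(C)=O)c1C(=O)O[C@@H](C)C2=O | intermediate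
33 | syn,syn-diol pentaacetate (pentaacetate of the target) | COc1c(OC(C)=O)cc2c(c1OC(C)=O)C(=O)O[C@H](C)[C@H](O)c1c(OC(C)=O)c(OC(C)=O)c(OC)c(OC(C)=O)c1C(=O)O[C@@H](C)[C@H]2O | intermediate
34 | CNP0086623.3 | COc1c(O)cc2c(c1O)C(=O)O[C@H](C)[C@H](O)c1c(O)c(O)c(OC)c(O)c1C(=O)O[C@@H](C)[C@H]2O | target

## Step count and least certain steps

Total step count: 19. Longest linear sequence: 15 steps (steps 1–3, then 4–7 or 8–11, then 12–19).

**Step 17 (key step).** Two processes are most likely to go wrong.
- Hydrogen abstraction may stall at the ring B methylene. It lies between two ortho substituents, so its C–H bonds sit close to the ring plane, and the acetylated rings are not electron-rich.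
- A benzylic alkoxyl radical formed from the hydroperoxide may fragment by β-scission, because the carbon radical it would expel is stabilised by the acyloxy oxygen; this would open the macrocycle.

The fallback avoids oxygen-centred radicals. It sets out from 30. Wohl–Ziegler bromination (NBS, light, PhCF3, 80 °C) should give the bis(benzylic bromide) F1, since the bromine atom is a smaller and more reactive abstractor. N-Methylmorpholine N-oxide in MeCN should then convert each C–Br into C=O by a Kornblum-type oxidation. The route is rejoined at 32.

**Step 18.** The most likely failure is poor facial selectivity. Both aryl ketones are twisted out of conjugation by their ortho substituents, and the conformation of the 12-membered ring, not the open-chain Felkin–Anh arrangement, may decide which face is exposed. Acetyl migration from the ring B phenol to the new benzylic oxygen is a second risk during work-up.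

The fallback replaces substrate control by reagent control in two passes, starting from 32. The ring A ketone has only one ortho substituent and should react first. It would be reduced with BH3·SMe2 and 2-methyl-CBS-oxazaborolidine, whose enantiomer is chosen for the (S)-carbinol according to whether the aryl group acts as the larger substituent, to give the ring A hydroxy ketone F2. Whichever catalyst enantiomer delivers the (R)-carbinol would then reduce the ring B ketone. The route is rejoined at 33.

**Step 19.** The likely failures are translactonisation of a freed benzylic hydroxyl onto the ortho lactone carbonyl, a 1,2-acyl shift from the neighbouring oxygen, and air oxidation of ring B. All three are promoted by even weakly basic conditions.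

The fallback changes the order of the last two operations, starting from 32. The acetates are removed first with NH4OAc in degassed aqueous methanol, while no benzylic hydroxyl is present, to give the pentaphenol diketone F3. The two ketones are then reduced with excess BH3·SMe2 and the product is released by methanol. The route is rejoined at 34.

**Step 15.** The likely failures are oligomerisation in place of 12-membered ring closure, and attack of the free hydroxyl on the ester of its own ring, which would split the molecule into six-membered lactones. The activated acid is di-ortho-substituted and reacts slowly.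

The fallback forms the ring B carboxyl and the second ester in one operation, starting from 23. HF·pyridine gives the iodo hydroxy ester F4. Intramolecular alkoxycarbonylation (Pd(OAc)2, Xantphos, CO at 1 atm, Et3N, toluene, 90 °C, slow addition) lets an acylpalladium intermediate, not an activated acid, acylate the hydroxyl. The route is rejoined at 28.

**Step 13.** The likely failure is intramolecular attack of the arylmagnesium on the ester six atoms away, an acyl transfer to carbon, or incomplete exchange at the crowded, electron-rich iodide.

The fallback avoids a carbanion. Starting from 23, hydroxycarbonylation with zerovalent palladium (Pd(OAc)2, Xantphos, CO at 1 atm, KOAc, DMF/H2O, 80 °C) should give 25 directly, with no new intermediate.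

**Step 8.** The likely failures are loss of LiBr from the ortho-lithiated bromide to give an aryne, and competing deprotonation at a benzylic ether carbon followed by rearrangement.

The fallback uses electrophilic chemistry, starting from 6. Vilsmeier–Haack formylation (POCl3, DMF) at the same activated position should give 2,4-bis(benzyloxy)-6-bromo-3-methoxybenzaldehyde F5. Baeyer–Villiger oxidation with mCPBA gives the aryl formate F6, and K2CO3 in methanol releases the phenol. The route is rejoined at 16.

## Further compounds

F1 | step 17 | bis(benzylic bromide) of 30 (both C–Br carbons as mixtures) | COc1c(OC(C)=O)cc2c(c1OC(C)=O)C(=O)O[C@H](C)C(Br)c1c(OC(C)=O)c(OC(C)=O)c(OC)c(OC(C)=O)c1C(=O)O[C@@H](C)C2Br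
F2 | step 18 | ring A hydroxy ketone (ring B ketone unreduced) | COc1c(OC(C)=O)cc2c(c1OC(C)=O)C(=O)O[C@H](C)C(=O)c1c(OC(C)=O)c(OC(C)=O)c(OC)c(OC(C)=O)c1C(=O)O[C@@H](C)[C@H]2O
F3 | step 19 | pentaphenol diketone diolide | COc1c(O)cc2c(c1O)C(=O)O[C@H](C)C(=O)c1c(O)c(O)c(OC)c(O)c1C(=O)O[C@@H](C)C2=O
F4 | step 15 | (2R)-1-[2,3,5-tris(benzyloxy)-6-iodo-4-methoxyphenyl]propan-2-yl 2,4-bis(benzyloxy)-6-[(2S)-2-hydroxypropyl]-3-methoxybenzoate | C[C@H](O)Cc1cc(OCc2ccccc2)c(OC)c(OCc2ccccc2)c1C(=O)O[C@H](C)Cc1c(I)c(OCc2ccccc2)c(OC)c(OCc2ccccc2)c1OCc1ccccc1
F0 | step 13 | none | none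
F5 | step 8 | 2,4-bis(benzyloxy)-6-bromo-3-methoxybenzaldehyde | COc1c(OCc2ccccc2)cc(Br)c(C=O)c1OCc1ccccc1
F6 | step 8 | 2,4-bis(benzyloxy)-6-bromo-3-methoxyphenyl formate | COc1c(OCc2ccccc2)cc(Br)c(OC=O)c1OCc1ccccc1
A1 | alternative 1 | 4-alkenyl-4-hydroxycyclobutenone with tert-butoxy and methoxy groups, the alkenyl group carrying the 2-(trimethylsilyl)ethyl ester and the (4R,5R)-dioxolane | O=C1C(OC(C)(C)C)=C(OC)C1(O)C(=C[C@H]2OC(C)(C)O[C@@H]2C)C(=O)OCC[Si](C)(C)C
A2 | alternative 1 | ring B hydroquinone 2-(trimethylsilyl)ethyl ester with the side chain as acetonide | C[C@H]1OC(C)(C)O[C@@H]1c1c(O)c(OC(C)(C)C)c(OC)c(O)c1C(=O)OCC[Si](C)(C)C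
A3 | alternative 2 | seco acid with free ring A carboxyl and terminal alkyne on the ring B propargylic silyl ether | OC(=O)c1c(OCc2ccccc2)c(OC)c(OCc2ccccc2)cc1[C@H](O[Si](C)(C)C(C)(C)C)[C@H](C)OC(=O)c1c(OCc2ccccc2)c(OC)c(OCc2ccccc2)c(OCc2ccccc2)c1[C@@H](O[Si](C)(C)C(C)(C)C)C#C
A4 | alternative 2 | 12-membered dilactone with an exocyclic methylene enol ester | COc1c(OCc3ccccc3)cc2c(c1OCc3ccccc3)C(=O)OC(=C)[C@H](O[Si](C)(C)C(C)(C)C)c1c(OCc3ccccc3)c(OCc3ccccc3)c(OC)c(OCc3ccccc3)c1C(=O)O[C@@H](C)[C@H]2O[Si](C)(C)C(C)(C)C
A5 | alternative 3 | 16-membered triketo lactone | O=C1CC(=O)C(OC)C(=O)CC(=O)[C@H](O[Si](C)(C)C(C)(C)C)[C@H](C)OC(=O)c2c(OCc3ccccc3)c(OC)c(OCc3ccccc3)c(OCc3ccccc3)c2[C@@H](O[Si](C)(C)C(C)(C)C)[C@@H](C)O1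
A6 | alternative 3 | protected dilactone with free ring A phenols | COc1c(O)cc2c(c1O)C(=O)O[C@H](C)[C@H](O[Si](C)(C)C(C)(C)C)c1c(OCc3ccccc3)c(OCc3ccccc3)c(OC)c(OCc3ccccc3)c1C(=O)O[C@@H](C)[C@H]2O[Si](C)(C)C(C)(C)C
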